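**Retrosynthetic overview**

1. The target is a 5,6,7,8-tetramethoxyflavone whose ring B carries OH on C2' and C4' and OMe on C5'. The last operation frees the C4' hydroxyl from a methoxymethyl ether (19 → 20).
2. The strategy rests on the 1,4-relationship on ring B between the C2' hydroxyl and the C5' methoxy group, the pattern left by a chromium carbene benzannulation. Ring B is cut at C5'–C6', C1'–C2' and C2'–C3' into the terminal alkyne 11 (C1', C6'), one carbonyl ligand (C2') and the methoxy[1-(methoxymethoxy)vinyl]carbene ligand of 17 (C5', C4', C3').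
3. Alkyne 11 comes by one-carbon homologation from aldehyde 10, and 10 from chromone ester 8. Ring C of 8 is closed by Claisen condensation and cyclodehydration of hydroxyacetophenone 5 with diethyl oxalate; 5 comes from 1,2,3,4-tetramethoxybenzene through phenol 4.
4. Complex 17 comes from methoxymethyl vinyl ether 13 (made from bromide 12), Cr(CO)6 and Me3OBF4.
5. Ring order: ring A is bought, ring C is closed in step 3, ring B is closed in step 9.

Key step: step 9

Remark: the target has no stereocentre; 1 and 12 are taken as purchasable, and 13 is made from 12 because it is not a routine catalogue item.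

**Route**

Step 1
Reactants: 1 1,2,3,4-tetramethoxybenzene
Product: 4 2,3,4,5-tetramethoxyphenol, via aryllithium 2 (not isolated), via dimethyl arylboronate 3 (not isolated)
Conditions: n-BuLi, TMEDA, THF, 0 °C; B(OMe)3, −78 °C → rt; AcOH, 30% H2O2, 0 °C → rt
Reagents that add atoms: hydrogen peroxide, OO
Why: Directed ortho-lithiation can only occur at the two equivalent ring C–H positions next to a methoxy group, and borylation followed by oxidative boron-to-oxygen aryl migration (hydroxydeboronation) should turn that carbon into the phenol carbon.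

Step 2
Reactants: 4 2,3,4,5-tetramethoxyphenol
Product: 5 1-(2-hydroxy-3,4,5,6-tetramethoxyphenyl)ethan-1-one
Conditions: AcOH, BF3·OEt2, 80 °C; aq. NaOAc work-up
Reagents that add atoms: acetic acid, CC(=O)O
Why: BF3-promoted Friedel–Crafts C-acylation (Fries-type, through the aryl acetate) can only take place at the single free ring position, which is ortho to the phenol, and the product is held as the chelated ortho-hydroxy ketone.

Step 3
Reactants: 5 1-(2-hydroxy-3,4,5,6-tetramethoxyphenyl)ethan-1-one; 6 diethyl oxalate
Product: 8 ethyl 5,6,7,8-tetramethoxy-4-oxo-4H-chromene-2-carboxylate, via dioxobutanoate 7 (not isolated)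
Conditions: NaOEt, EtOH, reflux; then conc. HCl, EtOH, reflux
Reagents that add atoms: none
Why: Crossed Claisen condensation of the methyl ketone enolate with non-enolisable diethyl oxalate gives the 2,4-dioxobutanoate, and acid then closes ring C by attack of the phenol oxygen on the 2-oxo group and loss of water, the standard chromone-2-carboxylate synthesis.

Step 4
Reactants: 8 ethyl 5,6,7,8-tetramethoxy-4-oxo-4H-chromene-2-carboxylate
Product: 9 2-(hydroxymethyl)-5,6,7,8-tetramethoxy-4H-chromen-4-one
Conditions: NaBH4, EtOH/THF, −10 → 0 °C; dil. HCl quench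
Reagents that add atoms: none
Why: In this chemoselective borohydride reduction the ester on C2 of the pyranone is strongly activated towards hydride, whereas the C4 carbonyl is a vinylogous ester and should remain untouched at 0 °C, so reduction should stop at the primary allylic alcohol.

Step 5
Reactants: 9 2-(hydroxymethyl)-5,6,7,8-tetramethoxy-4H-chromen-4-one
Product: 10 5,6,7,8-tetramethoxy-4-oxo-4H-chromene-2-carbaldehyde
Conditions: Dess–Martin periodinane, CH2Cl2, rt
Reagents that add atoms: none
Why: Dess–Martin oxidation converts the primary alcohol into the aldehyde under neutral, anhydrous conditions that spare the pyranone and the aryl methyl ethers and cannot over-oxidise.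

Step 6
Reactants: 10 5,6,7,8-tetramethoxy-4-oxo-4H-chromene-2-carbaldehyde
Product: 11 2-ethynyl-5,6,7,8-tetramethoxy-4H-chromen-4-one
Conditions: dimethyl (1-diazo-2-oxopropyl)phosphonate, K2CO3, MeOH/THF, 0 °C → rt, short reaction time
Reagents that add atoms: dimethyl (1-diazo-2-oxopropyl)phosphonate, COP(=O)(OC)C(=[N+]=[N-])C(C)=O
Why: In this Ohira–Bestmann homologation, methanolysis of the acetyl group releases the diazomethylphosphonate anion, which adds to the aldehyde, eliminates dimethyl phosphate and loses N2 to an alkylidene carbene that rearranges by 1,2-hydrogen shift to the terminal alkyne.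

Step 7
Reactants: 12 1-bromo-2-(methoxymethoxy)ethane
Product: 13 methoxymethyl vinyl ether
Conditions: powdered KOH, tetraglyme, 110 °C, product distilled out; redistilled from CaH2
Reagents that add atoms: none
Why: Base-promoted E2 dehydrobromination of a 2-alkoxyethyl bromide is the classical vinyl ether synthesis, and the formaldehyde acetal is inert to hydroxide.

Step 8
Reactants: 13 methoxymethyl vinyl ether; 14 chromium hexacarbonyl
Product: 17 pentacarbonyl{methoxy[1-(methoxymethoxy)vinyl]carbene}chromium, via vinyllithium 15 (not isolated), via lithium acylchromate 16 (not isolated)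
Conditions: s-BuLi, THF, −78 → −40 °C; Cr(CO)6, −78 °C → rt; solvent removed; Me3OBF4, CH2Cl2, 0 °C
Reagents that add atoms: trimethyloxonium tetrafluoroborate, C[O+](C)C.F[B-](F)(F)F
Why: In this Fischer carbene synthesis the vinyl ether is deprotonated at its oxygen-bearing sp2 carbon, the vinyllithium adds to a carbonyl ligand of Cr(CO)6 to give the acylchromate, and hard O-methylation by the oxonium salt should give the methoxycarbene complex.

Step 9
Reactants: 11 2-ethynyl-5,6,7,8-tetramethoxy-4H-chromen-4-one; 17 pentacarbonyl{methoxy[1-(methoxymethoxy)vinyl]carbene}chromium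
Product: 19 2-[2-hydroxy-5-methoxy-4-(methoxymethoxy)phenyl]-5,6,7,8-tetramethoxy-4H-chromen-4-one, via tricarbonylchromium arene complex 18 (not isolated)
Conditions: 17 (1.5 equiv), degassed THF, 55 °C, Ar; then air, MeCN, rt
Reagents that add atoms: none
Why: Heating expels one CO ligand from 17, alkyne 11 coordinates and inserts into the Cr=C bond with its CH terminus joined to the carbene carbon (C5'–C6'), and migration of a CO ligand onto the new carbene carbon (C1'–C2') gives a chromium-bound dienylketene. Ring B, the only ring formed, closes by 6π-electrocyclisation between the ketene carbon and the vinyl CH2 (C2'–C3'), and tautomerisation of the cyclohexadienone gives the phenol as its Cr(CO)3 π-complex 18, which should release 19 on exposure to air. The closest known reaction type is the Dötz benzannulation of alkenyl(methoxy)carbene complexes of chromium, including 1-oxygenated alkenyl ones such as dihydropyranyl complexes, with terminal and conjugated alkynes to 4-methoxyphenols. No stereocentre is created. The step needs the chromonyl group next to the new hydroxyl, and phenol formation in preference to cyclobutenone, furan or cyclopentannulation products: insertion places the larger alkyne substituent (chromon-2-yl rather than H) on the carbon that bonds to CO, alkenyl complexes in THF at about 50 °C favour the six-membered phenol, and the pyranone carbonyl sits 1,3 across ring C from the alkyne, too far to trap the vinylcarbene.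

Step 10
Reactants: 19 2-[2-hydroxy-5-methoxy-4-(methoxymethoxy)phenyl]-5,6,7,8-tetramethoxy-4H-chromen-4-one
Product: 20 2-(2,4-dihydroxy-5-methoxyphenyl)-5,6,7,8-tetramethoxy-4H-chromen-4-one
Conditions: 3 M aq. HCl, MeOH, 40 °C
Reagents that add atoms: none
Why: Acid-catalysed acetal exchange with methanol removes the aryl methoxymethyl ether, while the aryl methyl ethers (the peri 5-OMe included) and the pyranone are inert to dilute protic acid.

**Compound list**

1 | 1,2,3,4-tetramethoxybenzene | COc1ccc(OC)c(OC)c1OC | starting material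
2 | 2,3,4,5-tetramethoxyphenyllithium (formed in the flask) | [Li]c1cc(OC)c(OC)c(OC)c1OC | intermediate
3 | dimethyl (2,3,4,5-tetramethoxyphenyl)boronate (formed in the flask) | COB(OC)c1cc(OC)c(OC)c(OC)c1OC | intermediate
4 | 2,3,4,5-tetramethoxyphenol | Oc1cc(OC)c(OC)c(OC)c1OC | intermediate
5 | 1-(2-hydroxy-3,4,5,6-tetramethoxyphenyl)ethan-1-one | CC(=O)c1c(O)c(OC)c(OC)c(OC)c1OC | intermediate
6 | diethyl oxalate | CCOC(=O)C(=O)OCC | starting material
7 | ethyl 4-(2-hydroxy-3,4,5,6-tetramethoxyphenyl)-2,4-dioxobutanoate (formed in the flask) | CCOC(=O)C(=O)CC(=O)c1c(O)c(OC)c(OC)c(OC)c1OC | intermediate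
8 | ethyl 5,6,7,8-tetramethoxy-4-oxo-4H-chromene-2-carboxylate | CCOC(=O)c1cc(=O)c2c(OC)c(OC)c(OC)c(OC)c2o1 | intermediate
9 | 2-(hydroxymethyl)-5,6,7,8-tetramethoxy-4H-chromen-4-one | OCc1cc(=O)c2c(OC)c(OC)c(OC)c(OC)c2o1 | intermediate
10 | 5,6,7,8-tetramethoxy-4-oxo-4H-chromene-2-carbaldehyde | O=Cc1cc(=O)c2c(OC)c(OC)c(OC)c(OC)c2o1 | intermediate
11 | 2-ethynyl-5,6,7,8-tetramethoxy-4H-chromen-4-one | C#Cc1cc(=O)c2c(OC)c(OC)c(OC)c(OC)c2o1 | intermediate
12 | 1-bromo-2-(methoxymethoxy)ethane | BrCCOCOC | starting material
13 | methoxymethyl vinyl ether | C=COCOC | intermediate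
14 | chromium hexacarbonyl | O=C=[Cr](=C=O)(=C=O)(=C=O)(=C=O)=C=O | starting material
15 | 1-(methoxymethoxy)vinyllithium (formed in the flask) | [Li]C(=C)OCOC | intermediate
16 | lithium pentacarbonyl[2-(methoxymethoxy)acryloyl]chromate (formed in the flask) | [Li+].[O-]C(C(=C)OCOC)=[Cr](=C=O)(=C=O)(=C=O)(=C=O)=C=O | intermediate
17 | pentacarbonyl{methoxy[1-(methoxymethoxy)vinyl]carbene}chromium | COCOC(=C)C(OC)=[Cr](=C=O)(=C=O)(=C=O)(=C=O)=C=O | intermediate
18 | tricarbonylchromium π-complex of 19, metal on ring B (formed in the flask) | COCOc1cc(O)c(-c2cc(=O)c3c(OC)c(OC)c(OC)c(OC)c3o2)cc1OC.O=C=[Cr](=C=O)=C=O | intermediate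
19 | 2-[2-hydroxy-5-methoxy-4-(methoxymethoxy)phenyl]-5,6,7,8-tetramethoxy-4H-chromen-4-one | COCOc1cc(O)c(-c2cc(=O)c3c(OC)c(OC)c(OC)c(OC)c3o2)cc1OC | intermediate
20 | 2-(2,4-dihydroxy-5-methoxyphenyl)-5,6,7,8-tetramethoxy-4H-chromen-4-one | COc1cc(-c2cc(=O)c3c(OC)c(OC)c(OC)c(OC)c3o2)c(O)cc1O | target

**Step count**

Total steps: 10. Longest linear sequence: 8 (steps 1, 2, 3, 4, 5, 6, 9, 10); the carbene branch (steps 7, 8) joins at step 9.

**Steps most likely to fail**

Step 9. The electron-poor, conjugated alkyne may insert slowly or with imperfect regiocontrol. The dienylketene may divert to cyclobutenone or two-alkyne products. The electron-rich hydroquinone monoether may also oxidise during the air decomplexation. The fallback sets out from 5 and comes back at 20. Purchased 2,4-dihydroxy-5-methoxybenzaldehyde would be benzylated (BnBr, K2CO3, DMF) to 2,4-bis(benzyloxy)-5-methoxybenzaldehyde F1. Claisen–Schmidt condensation of F1 with 5 (KOH, EtOH, rt) should give (E)-3-[2,4-bis(benzyloxy)-5-methoxyphenyl]-1-(2-hydroxy-3,4,5,6-tetramethoxyphenyl)prop-2-en-1-one F2. Oxidative cyclisation with catalytic I2 in DMSO at 120 °C, which also converts any flavanone formed, should close ring C to 2-[2,4-bis(benzyloxy)-5-methoxyphenyl]-5,6,7,8-tetramethoxy-4H-chromen-4-one F3. Hydrogenolysis (H2, Pd/C, EtOAc/MeOH) would then give 20 directly.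

Step 6. Methoxide or methanol may add to the aldehyde-activated pyranone at C2 with ring opening, or add in 1,6-fashion to the terminal carbon of the product enynone, so the homologation may be accompanied by solvent addition. The fallback sets out from 5 and comes back at 11. Claisen–Schmidt condensation of 5 with 3-(triisopropylsilyl)propynal (KOH, EtOH, 0 °C) should give (E)-1-(2-hydroxy-3,4,5,6-tetramethoxyphenyl)-5-(triisopropylsilyl)pent-2-en-4-yn-1-one F4. Oxidative cyclisation with catalytic I2 in DMSO at 120 °C should give 5,6,7,8-tetramethoxy-2-[(triisopropylsilyl)ethynyl]-4H-chromen-4-one F5. Desilylation with TBAF buffered by AcOH in THF at 0 °C would give 11. This builds the alkyne into ring C formation and bypasses steps 3 to 6.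

Step 4. Hydride may add to C2 or C4 of the pyranone (over-reduction to chromanone or chromanol) instead of stopping at the ester. The fallback sets out from 5 and comes back at 10. Claisen condensation of 5 with ethyl acetate (NaH, THF, reflux) should give 1-(2-hydroxy-3,4,5,6-tetramethoxyphenyl)butane-1,3-dione F6. Cyclodehydration (catalytic H2SO4, AcOH, 90 °C) should give 5,6,7,8-tetramethoxy-2-methyl-4H-chromen-4-one F7. Riley oxidation of the vinylogously activated methyl group (SeO2, dioxane, reflux) would give aldehyde 10 without any hydride step.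

**Further compounds**

F1 | step 9 | 2,4-bis(benzyloxy)-5-methoxybenzaldehyde | O=Cc1cc(OC)c(OCc2ccccc2)cc1OCc1ccccc1
F2 | step 9 | (E)-3-[2,4-bis(benzyloxy)-5-methoxyphenyl]-1-(2-hydroxy-3,4,5,6-tetramethoxyphenyl)prop-2-en-1-one | COc1cc(/C=C/C(=O)c2c(O)c(OC)c(OC)c(OC)c2OC)c(OCc2ccccc2)cc1OCc1ccccc1
F3 | step 9 | 2-[2,4-bis(benzyloxy)-5-methoxyphenyl]-5,6,7,8-tetramethoxy-4H-chromen-4-one | COc1cc(-c2cc(=O)c3c(OC)c(OC)c(OC)c(OC)c3o2)c(OCc2ccccc2)cc1OCc1ccccc1
F4 | step 6 | (E)-1-(2-hydroxy-3,4,5,6-tetramethoxyphenyl)-5-(triisopropylsilyl)pent-2-en-4-yn-1-one | CC(C)[Si](C#C/C=C/C(=O)c1c(O)c(OC)c(OC)c(OC)c1OC)(C(C)C)C(C)C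
F5 | step 6 | 5,6,7,8-tetramethoxy-2-[(triisopropylsilyl)ethynyl]-4H-chromen-4-one | CC(C)[Si](C#Cc1cc(=O)c2c(OC)c(OC)c(OC)c(OC)c2o1)(C(C)C)C(C)C
F6 | step 4 | 1-(2-hydroxy-3,4,5,6-tetramethoxyphenyl)butane-1,3-dione | CC(=O)CC(=O)c1c(O)c(OC)c(OC)c(OC)c1OC
F7 | step 4 | 5,6,7,8-tetramethoxy-2-methyl-4H-chromen-4-one | Cc1cc(=O)c2c(OC)c(OC)c(OC)c(OC)c2o1
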